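Chain carbons are counted from C1 (the CH2 on the furan) to C12 (the Me2C= carbon); CO2H sits on C4 and CO2Me on C8, and the furan is the only ring and is never touched. The route rests on the open-chain C8–C9 bond. C8, an ester α-carbon, is made electrophilic by the γ-bromide of methyl (E)-4-bromobut-2-enoate, and a copper-catalysed SN2′ attack by the homoprenyl Grignard reagent (C9–C12) forms this bond and the C8 stereocentre in one operation, leaving a vinyl group at C8. The crotonate supplies the ester carbon, C8 and C7; its CH2 terminus later leaves as ethylene when cross-metathesis joins C7 to an auxiliary-derived (R)-α-allyl acid carrying C1–C6.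

Key step: step 2

Assumption: (R,R)-TaniaPhos, 1-[(dimethylamino)(2-diphenylphosphinophenyl)methyl]-2-diphenylphosphinoferrocene, is taken as the ligand enantiomer that leads to (S)-4; if a first run shows the opposite sense, the mirror-image ligand is used and nothing else changes.

Step 1
Reactants: 1 5-bromo-2-methylpent-2-ene
Product: 2 (4-methylpent-3-en-1-yl)magnesium bromide (titrated Et2O solution, used directly)
Conditions: Mg turnings (1.2 equiv), I2 (cat.), Et2O, gentle reflux then rt
Reagents that add atoms: magnesium, [Mg]
Why: Grignard formation by magnesium insertion into a primary alkyl bromide is routine, and the homoallylic reagent stays in its open-chain form because its cyclopropylcarbinyl equilibrium is degenerate.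

Step 2
Reactants: 2 (4-methylpent-3-en-1-yl)magnesium bromide; 3 methyl (E)-4-bromobut-2-enoate
Product: 4 methyl (S)-2-ethenyl-6-methylhept-5-enoate
Conditions: CuBr·SMe2 (5 mol%), (R,R)-TaniaPhos C43H39FeNP2 (6 mol%), CH2Cl2, −75 °C; 2 (1.2 equiv, Et2O) added over 3 h; MeOH then sat. aq NH4Cl at −75 °C
Reagents that add atoms: none
Why: Transmetalation of 2 to the monovalent copper–diphosphine complex gives an alkylcuprate that binds the enoate C=C anti to the C–Br bond, oxidative addition gives a trivalent copper σ-allyl species bonded at the former α-carbon, and fast reductive elimination forms C8–C9 before the allyl unit can relax to the linear isomer, the γ-bromide diverting the cuprate from conjugate addition to allylic substitution. The closest known reaction type is the copper/ferrocenyl-diphosphine-catalysed asymmetric allylic alkylation of 4-halocrotonates with primary alkyl Grignard reagents, applied here to a homoprenyl reagent. No ring is closed. The one new stereocentre, C8, is set by the chiral ligand on copper (pure catalyst control, since neither partner has a stereocentre). The step needs branched over linear substitution and one enantioface; the E geometry and bromide leaving group of 3, the unbranched primary Grignard reagent with its alkene remote, CH2Cl2 as solvent and slow addition at −75 °C (so that uncatalysed attack on the ester or on CH2Br stays negligible) secure both. The cold buffered quench keeps the doubly activated C8–H from moving the vinyl double bond into conjugation.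

Step 3
Reactants: 4 methyl (S)-2-ethenyl-6-methylhept-5-enoate
Product: 5 methyl (2S)-5,6-dibromo-2-ethenyl-6-methylheptanoate (both C5 epimers)
Conditions: Br2 (1.0 equiv), CH2Cl2, −78 °C, dark; aq Na2S2O3
Reagents that add atoms: bromine, BrBr
Why: Electrophilic bromine addition is far faster at the electron-rich trisubstituted C5=C6 alkene than at the vinyl group next to the ester-bearing carbon, so the isopropylidene unit is masked as a vicinal dibromide (alkene protection by bromination), which is required because the free 1,6-diene would undergo ring-closing metathesis to a cyclopentene in step 9 and would compete for diimide in step 10, and the neutral conditions leave the C2 stereocentre alone.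

Step 4
Reactants: 6 furan-3-carbaldehyde; 7 (3-carboxypropyl)triphenylphosphonium bromide
Product: 9 (Z)-5-(furan-3-yl)pent-4-enoic acid, via sodium carboxylate ylide 8 (not isolated)
Conditions: 7 (1.1 equiv), NaN(SiMe3)2 (2.2 equiv), THF, 0 °C; then 6, −78 °C to rt; 1 M HCl to pH 3
Reagents that add atoms: sodium bis(trimethylsilyl)amide, C[Si](C)(C)[N-][Si](C)(C)C.[Na+] (its sodium stays only in intermediate 8)
Why: Wittig olefination with the non-stabilised carboxylate ylide gives mainly the Z alkene, and the geometry is irrelevant because the alkene is reduced in the next step.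

Step 5
Reactants: 9 (Z)-5-(furan-3-yl)pent-4-enoic acid
Product: 10 5-(furan-3-yl)pentanoic acid
Conditions: H2 (1 atm), RhCl(PPh3)3 (3 mol%), toluene/EtOH 1:1, rt
Reagents that add atoms: none
Why: Homogeneous hydrogenation with the rhodium chloride–triphenylphosphine catalyst reduces the unhindered disubstituted alkene and does not hydrogenate the furan ring or the carboxylic acid.

Step 6
Reactants: 10 5-(furan-3-yl)pentanoic acid; 11 (S)-4-benzyloxazolidin-2-one
Product: 13 (S)-4-benzyl-3-[5-(furan-3-yl)pentanoyl]oxazolidin-2-one, via mixed pivalic anhydride 12 (not isolated)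
Conditions: PivCl (1.1 equiv), Et3N (2.5 equiv), THF, −20 °C; then LiCl (1.1 equiv), 11 (1.0 equiv), −20 °C to rt
Reagents that add atoms: pivaloyl chloride, CC(C)(C)C(Cl)=O (its acyl group stays only in intermediate 12)
Why: N-acylation of the oxazolidinone through the mixed anhydride works because the nucleophile attacks the less hindered acyl carbon, away from the tert-butyl group.

Step 7
Reactants: 13 (S)-4-benzyl-3-[5-(furan-3-yl)pentanoyl]oxazolidin-2-one; 14 allyl iodide (3-iodoprop-1-ene)
Product: 16 (S)-4-benzyl-3-[(2R)-2-[3-(furan-3-yl)propyl]pent-4-enoyl]oxazolidin-2-one, via sodium Z-enolate 15 (not isolated)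
Conditions: NaN(SiMe3)2 (1.1 equiv), THF, −78 °C; then 14 (3 equiv), −78 to −45 °C; sat. aq NH4Cl
Reagents that add atoms: sodium bis(trimethylsilyl)amide, C[Si](C)(C)[N-][Si](C)(C)C.[Na+] (its sodium stays only in intermediate 15)
Why: In this Evans asymmetric alkylation the chelated sodium Z-enolate is attacked by the reactive allylic iodide on the face opposite the benzyl group of the (S)-auxiliary, which sets the (R) α-centre that becomes C4 of the target.

Step 8
Reactants: 16 (S)-4-benzyl-3-[(2R)-2-[3-(furan-3-yl)propyl]pent-4-enoyl]oxazolidin-2-one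
Product: 18 (R)-2-[3-(furan-3-yl)propyl]pent-4-enoic acid, via lithium peroxycarboxylate 17 (not isolated)
Conditions: LiOH·H2O (2 equiv), 30% H2O2 (4 equiv), THF/H2O 3:1, 0 °C; aq Na2SO3; 1 M HCl to pH 3
Reagents that add atoms: hydrogen peroxide, OO; lithium hydroxide, [Li+].[OH-] (its lithium stays only in intermediate 17)
Why: Hydroperoxide anion cleaves the exocyclic imide carbonyl selectively (lithium hydroperoxide auxiliary removal) without epimerising the α-centre, sulfite reduces the peracid salt to the acid, and the furan and terminal alkene are inert to basic peroxide.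

Step 9
Reactants: 5 methyl (2S)-5,6-dibromo-2-ethenyl-6-methylheptanoate; 18 (R)-2-[3-(furan-3-yl)propyl]pent-4-enoic acid
Product: 19 (2R,4E,6S)-9,10-dibromo-2-[3-(furan-3-yl)propyl]-6-(methoxycarbonyl)-10-methylundec-4-enoic acid (C9 epimers, E expected to predominate)
Conditions: 5 (1.5 equiv), second-generation Grubbs catalyst RuCl2(=CHPh)(H2IMes)(PCy3) (5 mol%), 1,4-benzoquinone (10 mol%), CH2Cl2 (0.1 M), 40 °C, argon sweep
Reagents that add atoms: none
Why: Olefin cross-metathesis pairs the unhindered allyl group of 18 with the slower α-branched vinyl group of 5 so that the cross product is favoured over either homodimer and is driven by loss of ethylene, ring closure onto the isopropylidene carbon is impossible because that alkene is masked, benzoquinone suppresses ruthenium hydride double-bond migration so that C6 of the product (C8 of the target) keeps its configuration, and the alkene geometry is irrelevant because it is reduced next.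

Step 10
Reactants: 19 (2R,4E,6S)-9,10-dibromo-2-[3-(furan-3-yl)propyl]-6-(methoxycarbonyl)-10-methylundec-4-enoic acid
Product: 20 (2S,6R)-9,10-dibromo-2-[3-(furan-3-yl)propyl]-6-(methoxycarbonyl)-10-methylundecanoic acid (C9 epimers)
Conditions: KO2C–N=N–CO2K (10 equiv, portions), AcOH (20 equiv, slow addition), CH2Cl2, rt
Reagents that add atoms: none
Why: Diimide generated from the azodicarboxylate salt delivers H2 by concerted syn transfer to the only C=C bond that is neither aromatic nor masked, under metal-free and weakly acidic conditions that do not touch C–Br bonds, the furan, the ester or either stereocentre (diimide reduction).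

Step 11
Reactants: 20 (2S,6R)-9,10-dibromo-2-[3-(furan-3-yl)propyl]-6-(methoxycarbonyl)-10-methylundecanoic acid
Product: 21 (2S,6R)-2-[3-(furan-3-yl)propyl]-6-(methoxycarbonyl)-10-methylundec-9-enoic acid (CNP0266677.2)
Conditions: Zn dust (10 equiv), AcOH/Et2O 1:10, 0 °C to rt
Reagents that add atoms: none
Why: Zinc effects reductive elimination of the vicinal dibromide (classical debromination of a dibromide-protected alkene) and regenerates the C9=C10 alkene, which carries two identical methyl groups and so has no geometry, so that both bromide epimers converge on the target while the acid, ester, furan and both stereocentres are inert to zinc in acetic acid.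

Compound list
1 | 5-bromo-2-methylpent-2-ene | CC(C)=CCCBr | starting material
2 | (4-methylpent-3-en-1-yl)magnesium bromide | CC(C)=CCC[Mg]Br | intermediate
3 | methyl (E)-4-bromobut-2-enoate | COC(=O)/C=C/CBr | starting material
4 | methyl (S)-2-ethenyl-6-methylhept-5-enoate | COC(=O)[C@@H](CCC=C(C)C)C=C | intermediate
5 | methyl (2S)-5,6-dibromo-2-ethenyl-6-methylheptanoate (both C5 epimers) | COC(=O)[C@@H](CCC(Br)C(C)(C)Br)C=C | intermediate
6 | furan-3-carbaldehyde | O=Cc1ccoc1 | starting material
7 | (3-carboxypropyl)triphenylphosphonium bromide | OC(=O)CCC[P+](c1ccccc1)(c1ccccc1)c1ccccc1.[Br-] | starting material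
8 | sodium 4-(triphenylphosphoranylidene)butanoate (ylide) | [Na+].[O-]C(=O)CCC=P(c1ccccc1)(c1ccccc1)c1ccccc1 | intermediate
9 | (Z)-5-(furan-3-yl)pent-4-enoic acid | OC(=O)CC/C=C\c1ccoc1 | intermediate
10 | 5-(furan-3-yl)pentanoic acid | OC(=O)CCCCc1ccoc1 | intermediate
11 | (S)-4-benzyloxazolidin-2-one | O=C1N[C@@H](Cc2ccccc2)CO1 | starting material
12 | 5-(furan-3-yl)pentanoic pivalic anhydride | CC(C)(C)C(=O)OC(=O)CCCCc1ccoc1 | intermediate
13 | (S)-4-benzyl-3-[5-(furan-3-yl)pentanoyl]oxazolidin-2-one | O=C(CCCCc1ccoc1)N1[C@@H](Cc2ccccc2)COC1=O | intermediate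
14 | allyl iodide (3-iodoprop-1-ene) | C=CCI | starting material
15 | sodium (Z)-enolate of 13 | [Na+].[O-]/C(=C\CCCc1ccoc1)N1[C@@H](Cc2ccccc2)COC1=O | intermediate
16 | (S)-4-benzyl-3-[(2R)-2-[3-(furan-3-yl)propyl]pent-4-enoyl]oxazolidin-2-one | C=CC[C@@H](CCCc1ccoc1)C(=O)N1[C@@H](Cc2ccccc2)COC1=O | intermediate
17 | lithium (2R)-2-[3-(furan-3-yl)propyl]pent-4-eneperoxoate | C=CC[C@@H](CCCc1ccoc1)C(=O)O[O-].[Li+] | intermediate
18 | (R)-2-[3-(furan-3-yl)propyl]pent-4-enoic acid | C=CC[C@@H](CCCc1ccoc1)C(=O)O | intermediate
19 | (2R,4E,6S)-9,10-dibromo-2-[3-(furan-3-yl)propyl]-6-(methoxycarbonyl)-10-methylundec-4-enoic acid (C9 epimers) | COC(=O)[C@@H](CCC(Br)C(C)(C)Br)/C=C/C[C@@H](CCCc1ccoc1)C(=O)O | intermediate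
20 | (2S,6R)-9,10-dibromo-2-[3-(furan-3-yl)propyl]-6-(methoxycarbonyl)-10-methylundecanoic acid (C9 epimers) | COC(=O)[C@@H](CCC(Br)C(C)(C)Br)CCC[C@@H](CCCc1ccoc1)C(=O)O | intermediate
21 | (2S,6R)-2-[3-(furan-3-yl)propyl]-6-(methoxycarbonyl)-10-methylundec-9-enoic acid | COC(=O)[C@@H](CCC=C(C)C)CCC[C@@H](CCCc1ccoc1)C(=O)O | target

Total step count: 11.
Longest linear sequence: 8 steps (steps 4 to 11, from furan-3-carbaldehyde); the other branch is 6 steps (steps 1 to 3 and 9 to 11).

Steps most likely to fail

Step 2. The cuprate pathway may be outrun by uncatalysed Grignard attack, eroding branched-to-linear selectivity or enantiofacial control, or the vinyl double bond may migrate into conjugation during quench and isolation. The fallback sets out from 1. Methyl (E)-but-2-enoate (COC(=O)/C=C/C) is deprotonated with LiN(iPr)2 in THF/DMPU at −78 °C to its lithium dienolate F1, which is alkylated at the α-carbon by 1 (deconjugative enolate alkylation) to give racemic methyl 2-ethenyl-6-methylhept-5-enoate F2. Preparative chromatography on a chiral stationary phase then delivers 4, where the route is rejoined, and the unwanted methyl (R)-2-ethenyl-6-methylhept-5-enoate F3 is set aside.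

Step 9. Productive metathesis at the α-branched vinyl group may be slow, so that the acid homodimerises and the catalyst dies before two valuable fragments have crossed. The fallback sets out from 5 and moves the fragment union to an enolate alkylation.
- Cross-metathesis of 5 with a large excess of cheap (E)-1,4-dibromobut-2-ene (same ruthenium catalyst) should give the allylic bromide methyl (2S,3E)-5-bromo-2-(3,4-dibromo-4-methylpentyl)pent-3-enoate F4.
- Sodium enolate 15, made from 13 as in step 7, is alkylated by F4 at −78 °C, the reactive allylic bromide being added last so that alkylation outruns proton transfer from C2 of F4. This should give (S)-4-benzyl-3-[(2R,4E,6S)-9,10-dibromo-2-[3-(furan-3-yl)propyl]-6-(methoxycarbonyl)-10-methylundec-4-enoyl]oxazolidin-2-one F5.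
- Diimide reduction of F5 (KO2C–N=N–CO2K, AcOH) gives (S)-4-benzyl-3-[(2S,6R)-9,10-dibromo-2-[3-(furan-3-yl)propyl]-6-(methoxycarbonyl)-10-methylundecanoyl]oxazolidin-2-one F6.
- LiOH/H2O2 at 0 °C cleaves the auxiliary through lithium (2S,6R)-9,10-dibromo-2-[3-(furan-3-yl)propyl]-6-(methoxycarbonyl)-10-methylundecaneperoxoate F7, and sulfite reduction returns the route to 20.

Step 10. Diimide may reduce the hindered E-alkene incompletely, and long exposure may cost HBr from the tertiary bromide. The fallback sets out from 19 and inverts the order. Zn dust in AcOH/Et2O first unmasks the alkene to give (2R,4E,6S)-2-[3-(furan-3-yl)propyl]-6-(methoxycarbonyl)-10-methylundeca-4,9-dienoic acid F8. Hydrogenation with H2 and RhCl(PPh3)3 in toluene/EtOH, which reduces 1,2-disubstituted alkenes far faster than trisubstituted ones and leaves furans alone, then gives 21 directly.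

Further compounds
F1 | step 2 | lithium 1-methoxybuta-1,3-dien-1-olate (dienolate of methyl crotonate) | [Li+].[O-]C(OC)=CC=C
F2 | step 2 | racemic methyl 2-ethenyl-6-methylhept-5-enoate | COC(=O)C(CCC=C(C)C)C=C
F3 | step 2 | methyl (R)-2-ethenyl-6-methylhept-5-enoate | COC(=O)[C@H](CCC=C(C)C)C=C
F4 | step 9 | methyl (2S,3E)-5-bromo-2-(3,4-dibromo-4-methylpentyl)pent-3-enoate | COC(=O)[C@@H](CCC(Br)C(C)(C)Br)/C=C/CBr
F5 | step 9 | (S)-4-benzyl-3-[(2R,4E,6S)-9,10-dibromo-2-[3-(furan-3-yl)propyl]-6-(methoxycarbonyl)-10-methylundec-4-enoyl]oxazolidin-2-one | COC(=O)[C@@H](CCC(Br)C(C)(C)Br)/C=C/C[C@@H](CCCc1ccoc1)C(=O)N1[C@@H](Cc2ccccc2)COC1=O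
F6 | step 9 | (S)-4-benzyl-3-[(2S,6R)-9,10-dibromo-2-[3-(furan-3-yl)propyl]-6-(methoxycarbonyl)-10-methylundecanoyl]oxazolidin-2-one | COC(=O)[C@@H](CCC(Br)C(C)(C)Br)CCC[C@@H](CCCc1ccoc1)C(=O)N1[C@@H](Cc2ccccc2)COC1=O
F7 | step 9 | lithium (2S,6R)-9,10-dibromo-2-[3-(furan-3-yl)propyl]-6-(methoxycarbonyl)-10-methylundecaneperoxoate | COC(=O)[C@@H](CCC(Br)C(C)(C)Br)CCC[C@@H](CCCc1ccoc1)C(=O)O[O-].[Li+]
F8 | step 10 | (2R,4E,6S)-2-[3-(furan-3-yl)propyl]-6-(methoxycarbonyl)-10-methylundeca-4,9-dienoic acid | COC(=O)[C@@H](CCC=C(C)C)/C=C/C[C@@H](CCCc1ccoc1)C(=O)O
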